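**Retrosynthetic overview**
1. Target ⇐ Mitsunobu inversion at C14 of its 14-epimer, which comes from a chromium-mediated (Nozaki–Hiyama–Kishi-type) intramolecular allylation of an ω-formyl 3-(bromomethyl)butenolide (C1–C14 bond; closes the 14-membered ring last).
2. Bromomethylbutenolide ⇐ ring-closing metathesis of a 2-(bromomethyl)acrylate ester, made from Felkin-controlled vinyl addition to a C2 epoxy aldehyde (C1–C2 bond, sets C2).
3. Epoxy aldehyde ⇐ Sharpless kinetic resolution of a racemic C5 allylic alcohol (sets C3, C4, C5), then Mitsunobu inversion with acetic acid (installs the C5 acetate).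
4. C5–C6 bond ⇐ α-selective allylbarium addition of a C6–C14 allylic chloride to (E)-4-acetoxy-2-methylbut-2-enal.
5. C6–C14 chloride ⇐ geranyl acetate by ozonolysis, Z-selective iodo-olefination (C11=C12) and B-alkyl Suzuki coupling (C12–C13). Ring order: oxirane, then five-membered lactone (as butenolide), then the 14-membered carbocycle.

Assumption: the macrocycles 24 and 26 are named with cembrane numbering (C1 carries C15, C2 carries the lactone oxygen, C16 is the lactone carbonyl, C17 the exocyclic CH2), the SMILES strings are authoritative, and 5, 9 and 17 are taken as purchasable.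

**Step 1**
Reactants: 1 geranyl acetate [(2E)-3,7-dimethylocta-2,6-dien-1-yl acetate]
Product: 2 (2E)-3-methyl-6-oxohex-2-en-1-yl acetate
Conditions: O3 (1.0 equiv), pyridine, CH2Cl2, −78 °C; then Me2S, −78 °C→rt
Reagents that add atoms: ozone, [O-][O+]=O
Why: Chemoselective ozonolysis cleaves the electron-rich terminal trisubstituted alkene while the alkene deactivated by the allylic acetate survives, so the 2E geometry (future C7=C8) is carried through and no stereocentre is formed.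

**Step 2**
Reactants: 2 (2E)-3-methyl-6-oxohex-2-en-1-yl acetate
Product: 3 (2E,6Z)-7-iodo-3-methylocta-2,6-dien-1-yl acetate
Conditions: [Ph3PEt]I, n-BuLi, THF, 0 °C; I2, −78 °C; NaN(SiMe3)2, −20 °C; then 2, −78 °C
Reagents that add atoms: ethyltriphenylphosphonium iodide, CC[P+](c1ccccc1)(c1ccccc1)c1ccccc1.[I-]; iodine, [I][I]
Why: Stork–Zhao-type Wittig olefination with the α-iodo ylide Ph3P=C(I)CH3 proceeds through the kinetic cis-oxaphosphetane and gives the (Z)-2-iodoalkene, which fixes the later 11Z trisubstituted alkene.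

**Step 3**
Reactants: 3 (2E,6Z)-7-iodo-3-methylocta-2,6-dien-1-yl acetate
Product: 4 (2E,6Z)-7-iodo-3-methylocta-2,6-dien-1-ol
Conditions: K2CO3 (0.1 equiv), MeOH, rt
Reagents that add atoms: none
Why: Carbonate-catalysed transesterification removes the allylic acetate, which could otherwise ionise on zerovalent palladium in the next step, and leaves the vinyl iodide untouched.

**Step 4**
Reactants: 4 (2E,6Z)-7-iodo-3-methylocta-2,6-dien-1-ol; 5 tert-butyldimethyl(vinyloxy)silane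
Product: 7 (2E,6Z)-9-[(tert-butyldimethylsilyl)oxy]-3,7-dimethylnona-2,6-dien-1-ol, via alkyl-9-BBN borane 6 (not isolated)
Conditions: 5, 9-BBN, THF, 0 °C→rt; then 4, PdCl2(dppf) (5 mol %), AsPh3, Cs2CO3, DMF–H2O, rt
Reagents that add atoms: none
Why: B-alkyl Suzuki–Miyaura coupling: hydroboration of the enol ether puts boron on the terminal carbon, and the sp3–sp2 coupling retains the vinyl iodide geometry, so C12–C13 is formed with the 11Z alkene intact.

**Step 5**
Reactants: 7 (2E,6Z)-9-[(tert-butyldimethylsilyl)oxy]-3,7-dimethylnona-2,6-dien-1-ol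
Product: 8 tert-butyl{[(3Z,7E)-9-chloro-3,7-dimethylnona-3,7-dien-1-yl]oxy}dimethylsilane
Conditions: N-chlorosuccinimide, Me2S, CH2Cl2, −20→0 °C
Reagents that add atoms: N-chlorosuccinimide, ClN1C(=O)CCC1=O
Why: Corey–Kim-type chlorination displaces the alkoxysulfonium by chloride in an SN2 sense, giving the primary allylic chloride without allylic transposition or loss of alkene geometry.

**Step 6**
Reactants: 8 tert-butyl{[(3Z,7E)-9-chloro-3,7-dimethylnona-3,7-dien-1-yl]oxy}dimethylsilane; 9 (2E)-3-methyl-4-oxobut-2-en-1-yl acetate [(E)-4-acetoxy-2-methylbut-2-enal]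
Product: 11 rac-(2E,6E,10Z)-13-[(tert-butyldimethylsilyl)oxy]-4-hydroxy-3,7,11-trimethyltrideca-2,6,10-trien-1-yl acetate, via allylbarium chloride 10 (not isolated)
Conditions: BaI2, LiC12H10 (lithium biphenylide, 2 equiv), THF, rt; 8, −78 °C; then 9, −78 °C; H2O
Reagents that add atoms: none
Why: Allylbarium reagents add 1,2 to aldehydes at their unsubstituted α-carbon with retention of alkene geometry, so the C5–C6 bond forms as the linear homoallylic alcohol (7E kept, C5 racemic) and the acetate is not attacked at −78 °C.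

**Step 7**
Reactants: 11 rac-(2E,6E,10Z)-13-[(tert-butyldimethylsilyl)oxy]-4-hydroxy-3,7,11-trimethyltrideca-2,6,10-trien-1-yl acetate
Product: 12 [(2S,3S)-3-{(1S,3E,7Z)-10-[(tert-butyldimethylsilyl)oxy]-1-hydroxy-4,8-dimethyldeca-3,7-dien-1-yl}-3-methyloxiran-2-yl]methyl acetate
Conditions: Ti(OiPr)4 (0.2 equiv), L-(+)-diisopropyl tartrate (0.25 equiv), t-BuOOH (0.55 equiv), 4 Å MS, CH2Cl2, −20 °C
Reagents that add atoms: tert-butyl hydroperoxide, CC(C)(C)OO
Why: Sharpless kinetic resolution: with L-(+)-tartrate the (4S)-enantiomer of 11 is epoxidised far faster than its antipode and hydroxyl-directed oxygen transfer gives the erythro (2S,3S)-epoxide, so C3, C4 and C5 of the target skeleton are fixed at once while the (4R)-alcohol stays behind.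

**Step 8**
Reactants: 12 [(2S,3S)-3-{(1S,3E,7Z)-10-[(tert-butyldimethylsilyl)oxy]-1-hydroxy-4,8-dimethyldeca-3,7-dien-1-yl}-3-methyloxiran-2-yl]methyl acetate
Product: 13 [(2S,3S)-3-{(1R,3E,7Z)-1-acetoxy-10-[(tert-butyldimethylsilyl)oxy]-4,8-dimethyldeca-3,7-dien-1-yl}-3-methyloxiran-2-yl]methyl acetate
Conditions: PPh3, DIAD, AcOH, toluene, 0 °C→rt
Reagents that add atoms: acetic acid, CC(O)=O
Why: Mitsunobu reaction: SN2 displacement of the phosphonium-activated hydroxyl by acetate inverts C5 (S to R) and installs the target's C5 acetate in the threo relationship to the epoxide that directed epoxidation cannot give.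

**Step 9**
Reactants: 13 [(2S,3S)-3-{(1R,3E,7Z)-1-acetoxy-10-[(tert-butyldimethylsilyl)oxy]-4,8-dimethyldeca-3,7-dien-1-yl}-3-methyloxiran-2-yl]methyl acetate
Product: 14 (1R,3E,7Z)-10-[(tert-butyldimethylsilyl)oxy]-1-[(2S,3S)-3-(hydroxymethyl)-2-methyloxiran-2-yl]-4,8-dimethyldeca-3,7-dien-1-yl acetate
Conditions: K2CO3 (0.1 equiv), MeOH, −10 °C
Reagents that add atoms: none
Why: Selective transesterification: the unhindered primary acetate is cleaved much faster than the secondary acetate next to the fully substituted epoxide carbon, and the trans arrangement across the epoxide rules out acyl migration.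

**Step 10**
Reactants: 14 (1R,3E,7Z)-10-[(tert-butyldimethylsilyl)oxy]-1-[(2S,3S)-3-(hydroxymethyl)-2-methyloxiran-2-yl]-4,8-dimethyldeca-3,7-dien-1-yl acetate
Product: 15 (1R,3E,7Z)-10-[(tert-butyldimethylsilyl)oxy]-1-[(2S,3R)-3-formyl-2-methyloxiran-2-yl]-4,8-dimethyldeca-3,7-dien-1-yl acetate
Conditions: Dess–Martin periodinane, pyridine, CH2Cl2, 0 °C→rt
Reagents that add atoms: none
Why: Dess–Martin oxidation converts the primary epoxy alcohol to the epoxy aldehyde under near-neutral conditions without epimerising the epoxide carbon (the descriptor changes to R only through CIP priorities).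

**Step 11**
Reactants: 15 (1R,3E,7Z)-10-[(tert-butyldimethylsilyl)oxy]-1-[(2S,3R)-3-formyl-2-methyloxiran-2-yl]-4,8-dimethyldeca-3,7-dien-1-yl acetate
Product: 16 (1R,3E,7Z)-10-[(tert-butyldimethylsilyl)oxy]-1-{(2S,3S)-3-[(1S)-1-hydroxyprop-2-en-1-yl]-2-methyloxiran-2-yl}-4,8-dimethyldeca-3,7-dien-1-yl acetate
Conditions: CH2=CHMgBr (1.2 equiv), THF, −78 °C; H2O; chromatographic removal of the minor epimer
Reagents that add atoms: vinylmagnesium bromide, C=C[Mg]Br
Why: Felkin–Anh (Cornforth) controlled Grignard addition: with the epoxide C–O bond anti to the carbonyl, the vinyl group attacks past the epoxide hydrogen and gives the anti epoxy alcohol, which sets C2 as S, and the acetate is not touched at −78 °C.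

**Step 12**
Reactants: 16 (1R,3E,7Z)-10-[(tert-butyldimethylsilyl)oxy]-1-{(2S,3S)-3-[(1S)-1-hydroxyprop-2-en-1-yl]-2-methyloxiran-2-yl}-4,8-dimethyldeca-3,7-dien-1-yl acetate; 17 2-(bromomethyl)prop-2-enoic acid
Product: 19 (1S)-1-[(2S,3S)-3-{(1R,3E,7Z)-1-acetoxy-10-[(tert-butyldimethylsilyl)oxy]-4,8-dimethyldeca-3,7-dien-1-yl}-3-methyloxiran-2-yl]prop-2-en-1-yl 2-(bromomethyl)prop-2-enoate, via acid chloride 18 (not isolated)
Conditions: 17, (COCl)2, DMF (cat.), CH2Cl2, 0 °C→rt; then 16, 2,6-lutidine, CH2Cl2, −20→0 °C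
Reagents that add atoms: none
Why: O-Acylation by the acid chloride proceeds with retention at C2, and the hindered non-nucleophilic base avoids SN2' attack on the allylic bromide.

**Step 13**
Reactants: 19 (1S)-1-[(2S,3S)-3-{(1R,3E,7Z)-1-acetoxy-10-[(tert-butyldimethylsilyl)oxy]-4,8-dimethyldeca-3,7-dien-1-yl}-3-methyloxiran-2-yl]prop-2-en-1-yl 2-(bromomethyl)prop-2-enoate
Product: 20 (1R,3E,7Z)-1-{(2S,3S)-3-[(2S)-4-(bromomethyl)-5-oxo-2,5-dihydrofuran-2-yl]-2-methyloxiran-2-yl}-10-[(tert-butyldimethylsilyl)oxy]-4,8-dimethyldeca-3,7-dien-1-yl acetate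
Conditions: second-generation Grubbs catalyst RuCl2(=CHPh)(PCy3)(H2IMes) (10 mol %), toluene (0.005 M), 70 °C
Reagents that add atoms: none
Why: Ring-closing metathesis between the vinyl group and the acrylate closes the five-membered butenolide much faster than the catalyst engages the trisubstituted alkenes, and C2 is not touched.

**Step 14**
Reactants: 20 (1R,3E,7Z)-1-{(2S,3S)-3-[(2S)-4-(bromomethyl)-5-oxo-2,5-dihydrofuran-2-yl]-2-methyloxiran-2-yl}-10-[(tert-butyldimethylsilyl)oxy]-4,8-dimethyldeca-3,7-dien-1-yl acetate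
Product: 21 (1R,3E,7Z)-1-{(2S,3S)-3-[(2S)-4-(bromomethyl)-5-oxo-2,5-dihydrofuran-2-yl]-2-methyloxiran-2-yl}-10-hydroxy-4,8-dimethyldeca-3,7-dien-1-yl acetate
Conditions: HF·pyridine, pyridine, THF, 0 °C
Reagents that add atoms: none
Why: Buffered acidic fluoride desilylation frees the primary alcohol without a basic or nucleophilic fluoride source that would attack the allylic bromide or the base-sensitive butenolide, and the epoxide, flanked by two electron-withdrawing oxygenated carbons, resists opening.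

**Step 15**
Reactants: 21 (1R,3E,7Z)-1-{(2S,3S)-3-[(2S)-4-(bromomethyl)-5-oxo-2,5-dihydrofuran-2-yl]-2-methyloxiran-2-yl}-10-hydroxy-4,8-dimethyldeca-3,7-dien-1-yl acetate
Product: 22 (1R,3E,7Z)-1-{(2S,3S)-3-[(2S)-4-(bromomethyl)-5-oxo-2,5-dihydrofuran-2-yl]-2-methyloxiran-2-yl}-4,8-dimethyl-10-oxodeca-3,7-dien-1-yl acetate
Conditions: Dess–Martin periodinane, pyridine, CH2Cl2, 0 °C; used at once
Reagents that add atoms: none
Why: Buffered Dess–Martin oxidation gives the β,γ-unsaturated aldehyde without moving the 11Z alkene into conjugation.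

**Step 16**
Reactants: 22 (1R,3E,7Z)-1-{(2S,3S)-3-[(2S)-4-(bromomethyl)-5-oxo-2,5-dihydrofuran-2-yl]-2-methyloxiran-2-yl}-4,8-dimethyl-10-oxodeca-3,7-dien-1-yl acetate
Product: 24 (1R,2S,3S,4S,5R,14S,7E,11Z)-5-acetoxy-3,4-epoxy-14-hydroxycembra-7,11,15(17)-trien-16,2-olide, via allylchromium dichloride 23 (not isolated)
Conditions: CrCl2 (8 equiv), 4 Å MS, THF (0.003 M, slow addition of 22), rt; H2O
Reagents that add atoms: none
Why: Nozaki–Hiyama–Kishi-type allylation: the allylchromium attacks the aldehyde through its γ-carbon C1 on the face opposite the C2 side chain (trans-lactone, 1R) in a closed chair transition state, where the ring-locked E-type allyl unit and an equatorial aldehyde chain give the 1,14-anti adduct (14S) and shift the double bond to the exocyclic methylene.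

**Step 17**
Reactants: 24 (1R,2S,3S,4S,5R,14S,7E,11Z)-5-acetoxy-3,4-epoxy-14-hydroxycembra-7,11,15(17)-trien-16,2-olide
Product: 26 (1R,2S,3S,4S,5R,14R,7E,11Z)-5-acetoxy-3,4-epoxy-14-hydroxycembra-7,11,15(17)-trien-16,2-olide (CNP0283244.1), via C14 formate ester 25 (not isolated)
Conditions: PPh3, DIAD, HCO2H, THF, 0 °C→rt; then MeOH, NaHCO3 (cat.), rt
Reagents that add atoms: formic acid, OC=O
Why: Mitsunobu reaction: SN2 displacement of the activated C14 hydroxyl by formate inverts C14 (S to R), and the formate, far more labile than the hindered C5 acetate, is removed by bicarbonate-catalysed methanolysis.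

**Compound list**
1 | geranyl acetate, (2E)-3,7-dimethylocta-2,6-dien-1-yl acetate | CC(C)=CCC/C(C)=C/COC(C)=O | starting material
2 | (2E)-3-methyl-6-oxohex-2-en-1-yl acetate | O=CCC/C(C)=C/COC(C)=O | intermediate
3 | (2E,6Z)-7-iodo-3-methylocta-2,6-dien-1-yl acetate | I/C(C)=C\CC/C(C)=C/COC(C)=O | intermediate
4 | (2E,6Z)-7-iodo-3-methylocta-2,6-dien-1-ol | I/C(C)=C\CC/C(C)=C/CO | intermediate
5 | tert-butyldimethyl(vinyloxy)silane | C=CO[Si](C)(C)C(C)(C)C | starting material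
6 | 9-{2-[(tert-butyldimethylsilyl)oxy]ethyl}-9-borabicyclo[3.3.1]nonane | CC(C)(C)[Si](C)(C)OCCB1C2CCCC1CCC2 | intermediate
7 | (2E,6Z)-9-[(tert-butyldimethylsilyl)oxy]-3,7-dimethylnona-2,6-dien-1-ol | CC(C)(C)[Si](C)(C)OCC/C(C)=C\CC/C(C)=C/CO | intermediate
8 | tert-butyl{[(3Z,7E)-9-chloro-3,7-dimethylnona-3,7-dien-1-yl]oxy}dimethylsilane | CC(C)(C)[Si](C)(C)OCC/C(C)=C\CC/C(C)=C/CCl | intermediate
9 | (2E)-3-methyl-4-oxobut-2-en-1-yl acetate, (E)-4-acetoxy-2-methylbut-2-enal | O=C/C(C)=C/COC(C)=O | starting material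
10 | chlorido{(2E,6Z)-9-[(tert-butyldimethylsilyl)oxy]-3,7-dimethylnona-2,6-dien-1-yl}barium | CC(C)(C)[Si](C)(C)OCC/C(C)=C\CC/C(C)=C/C[Ba]Cl | intermediate
11 | rac-(2E,6E,10Z)-13-[(tert-butyldimethylsilyl)oxy]-4-hydroxy-3,7,11-trimethyltrideca-2,6,10-trien-1-yl acetate | CC(C)(C)[Si](C)(C)OCC/C(C)=C\CC/C(C)=C/CC(O)/C(C)=C/COC(C)=O | intermediate
12 | [(2S,3S)-3-{(1S,3E,7Z)-10-[(tert-butyldimethylsilyl)oxy]-1-hydroxy-4,8-dimethyldeca-3,7-dien-1-yl}-3-methyloxiran-2-yl]methyl acetate | CC(C)(C)[Si](C)(C)OCC/C(C)=C\CC/C(C)=C/C[C@H](O)[C@]1(C)O[C@H]1COC(C)=O | intermediate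
13 | [(2S,3S)-3-{(1R,3E,7Z)-1-acetoxy-10-[(tert-butyldimethylsilyl)oxy]-4,8-dimethyldeca-3,7-dien-1-yl}-3-methyloxiran-2-yl]methyl acetate | CC(C)(C)[Si](C)(C)OCC/C(C)=C\CC/C(C)=C/C[C@@H](OC(C)=O)[C@]1(C)O[C@H]1COC(C)=O | intermediate
14 | (1R,3E,7Z)-10-[(tert-butyldimethylsilyl)oxy]-1-[(2S,3S)-3-(hydroxymethyl)-2-methyloxiran-2-yl]-4,8-dimethyldeca-3,7-dien-1-yl acetate | CC(C)(C)[Si](C)(C)OCC/C(C)=C\CC/C(C)=C/C[C@@H](OC(C)=O)[C@]1(C)O[C@H]1CO | intermediate
15 | (1R,3E,7Z)-10-[(tert-butyldimethylsilyl)oxy]-1-[(2S,3R)-3-formyl-2-methyloxiran-2-yl]-4,8-dimethyldeca-3,7-dien-1-yl acetate | CC(C)(C)[Si](C)(C)OCC/C(C)=C\CC/C(C)=C/C[C@@H](OC(C)=O)[C@]1(C)O[C@H]1C=O | intermediate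
16 | (1R,3E,7Z)-10-[(tert-butyldimethylsilyl)oxy]-1-{(2S,3S)-3-[(1S)-1-hydroxyprop-2-en-1-yl]-2-methyloxiran-2-yl}-4,8-dimethyldeca-3,7-dien-1-yl acetate | CC(C)(C)[Si](C)(C)OCC/C(C)=C\CC/C(C)=C/C[C@@H](OC(C)=O)[C@]1(C)O[C@H]1[C@@H](O)C=C | intermediate
17 | 2-(bromomethyl)prop-2-enoic acid | OC(=O)C(=C)CBr | starting material
18 | 2-(bromomethyl)prop-2-enoyl chloride | ClC(=O)C(=C)CBr | intermediate
19 | (1S)-1-[(2S,3S)-3-{(1R,3E,7Z)-1-acetoxy-10-[(tert-butyldimethylsilyl)oxy]-4,8-dimethyldeca-3,7-dien-1-yl}-3-methyloxiran-2-yl]prop-2-en-1-yl 2-(bromomethyl)prop-2-enoate | CC(C)(C)[Si](C)(C)OCC/C(C)=C\CC/C(C)=C/C[C@@H](OC(C)=O)[C@]1(C)O[C@H]1[C@@H](OC(=O)C(=C)CBr)C=C | intermediate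
20 | (1R,3E,7Z)-1-{(2S,3S)-3-[(2S)-4-(bromomethyl)-5-oxo-2,5-dihydrofuran-2-yl]-2-methyloxiran-2-yl}-10-[(tert-butyldimethylsilyl)oxy]-4,8-dimethyldeca-3,7-dien-1-yl acetate | CC(C)(C)[Si](C)(C)OCC/C(C)=C\CC/C(C)=C/C[C@@H](OC(C)=O)[C@]1(C)O[C@H]1[C@@H]2C=C(CBr)C(=O)O2 | intermediate
21 | (1R,3E,7Z)-1-{(2S,3S)-3-[(2S)-4-(bromomethyl)-5-oxo-2,5-dihydrofuran-2-yl]-2-methyloxiran-2-yl}-10-hydroxy-4,8-dimethyldeca-3,7-dien-1-yl acetate | OCC/C(C)=C\CC/C(C)=C/C[C@@H](OC(C)=O)[C@]1(C)O[C@H]1[C@@H]2C=C(CBr)C(=O)O2 | intermediate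
22 | (1R,3E,7Z)-1-{(2S,3S)-3-[(2S)-4-(bromomethyl)-5-oxo-2,5-dihydrofuran-2-yl]-2-methyloxiran-2-yl}-4,8-dimethyl-10-oxodeca-3,7-dien-1-yl acetate | O=CC/C(C)=C\CC/C(C)=C/C[C@@H](OC(C)=O)[C@]1(C)O[C@H]1[C@@H]2C=C(CBr)C(=O)O2 | intermediate
23 | allylchromium dichloride derived from 22 (CH2CrCl2 in place of CH2Br; trivalent chromium) | O=CC/C(C)=C\CC/C(C)=C/C[C@@H](OC(C)=O)[C@]1(C)O[C@H]1[C@@H]2C=C(C[Cr](Cl)Cl)C(=O)O2 | intermediate
24 | (1R,2S,3S,4S,5R,14S,7E,11Z)-5-acetoxy-3,4-epoxy-14-hydroxycembra-7,11,15(17)-trien-16,2-olide (14-epimer of 26) | C=C1C(=O)O[C@H]2[C@H]1[C@@H](O)C/C(C)=C\CC/C(C)=C/C[C@@H](OC(C)=O)[C@]1(C)O[C@@H]21 | intermediate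
25 | 14-O-formate of 26 | C=C1C(=O)O[C@H]2[C@H]1[C@H](OC=O)C/C(C)=C\CC/C(C)=C/C[C@@H](OC(C)=O)[C@]1(C)O[C@@H]21 | intermediate
26 | (1R,2S,3S,4S,5R,14R,7E,11Z)-5-acetoxy-3,4-epoxy-14-hydroxycembra-7,11,15(17)-trien-16,2-olide (CNP0283244.1) | C=C1C(=O)O[C@H]2[C@H]1[C@H](O)C/C(C)=C\CC/C(C)=C/C[C@@H](OC(C)=O)[C@]1(C)O[C@@H]21 | target

**Totals and risks**
Total step count: 17. Longest linear sequence: 17 steps (1 to 26); 5, 9 and 17 enter as purchased materials.

Most likely to fail, first: step 16. The high-dilution chromium-mediated ring closure may give oligomers, may translactonise through the chromium alkoxide, or may not follow the predicted facial course. The fallback sets out from 20 and comes back at 24, replacing the reducing metal by a thermal intramolecular allylboration. Borylation of 20 (B2pin2, Pd(dba)2 cat., toluene, 50 °C) gives the pinacol allylboronate analogue of 20 (CH2Bpin in place of CH2Br) F4. HF·pyridine then gives the pinacol allylboronate analogue of 21 (CH2Bpin in place of CH2Br) F5, and Dess–Martin oxidation gives the pinacol allylboronate analogue of 22 (CH2Bpin in place of CH2Br) F6. Heating F6 in toluene at 0.003 M (60–80 °C) closes the ring through the same chair transition state to the 14-O-pinacolboryl ester of 24 F7, which aqueous work-up hydrolyses to 24.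

Second: step 17. The Mitsunobu inversion at a ring carbinol next to the acidic C1–H may give elimination to a diene, carbonyl participation, or phosphine addition to the methylene lactone. The fallback sets out from 24 and comes back at 26 by sulfonate displacement with nitrite (Lattrell–Dax inversion). Tf2O and pyridine in CH2Cl2 at −30 °C give the 14-O-trifluoromethanesulfonate of 24 F8. KNO2 and 18-crown-6 in DMF at rt displace it with inversion to the 14-O-nitrite of 26 F9, which aqueous work-up hydrolyses to 26.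

Third: step 8. SN2 at a carbinol flanked by the fully substituted epoxide carbon may be slow or give elimination. The fallback sets out from 11 and comes back at 14 without any inversion. It uses the enantiomer of 11 that step 7 leaves unreacted, (2E,4R,6E,10Z)-13-[(tert-butyldimethylsilyl)oxy]-4-hydroxy-3,7,11-trimethyltrideca-2,6,10-trien-1-yl acetate F1, which already has the C5 configuration of the target. Acetylation (Ac2O, pyridine, DMAP) gives (2E,4R,6E,10Z)-13-[(tert-butyldimethylsilyl)oxy]-3,7,11-trimethyltrideca-2,6,10-triene-1,4-diyl diacetate F2. K2CO3 in MeOH at −10 °C removes the primary acetate to give (2E,4R,6E,10Z)-13-[(tert-butyldimethylsilyl)oxy]-1-hydroxy-3,7,11-trimethyltrideca-2,6,10-trien-4-yl acetate F3. Reagent-controlled Sharpless epoxidation through the primary allylic hydroxyl (Ti(OiPr)4, L-(+)-diethyl tartrate, t-BuOOH, 4 Å MS, CH2Cl2, −20 °C) then delivers 14.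

**Further compounds**
F1 | step 8 | (2E,4R,6E,10Z)-13-[(tert-butyldimethylsilyl)oxy]-4-hydroxy-3,7,11-trimethyltrideca-2,6,10-trien-1-yl acetate | CC(C)(C)[Si](C)(C)OCC/C(C)=C\CC/C(C)=C/C[C@@H](O)/C(C)=C/COC(C)=O
F2 | step 8 | (2E,4R,6E,10Z)-13-[(tert-butyldimethylsilyl)oxy]-3,7,11-trimethyltrideca-2,6,10-triene-1,4-diyl diacetate | CC(C)(C)[Si](C)(C)OCC/C(C)=C\CC/C(C)=C/C[C@@H](OC(C)=O)/C(C)=C/COC(C)=O
F3 | step 8 | (2E,4R,6E,10Z)-13-[(tert-butyldimethylsilyl)oxy]-1-hydroxy-3,7,11-trimethyltrideca-2,6,10-trien-4-yl acetate | CC(C)(C)[Si](C)(C)OCC/C(C)=C\CC/C(C)=C/C[C@@H](OC(C)=O)/C(C)=C/CO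
F4 | step 16 | pinacol allylboronate analogue of 20 (CH2Bpin in place of CH2Br) | CC(C)(C)[Si](C)(C)OCC/C(C)=C\CC/C(C)=C/C[C@@H](OC(C)=O)[C@]1(C)O[C@H]1[C@@H]2C=C(CB3OC(C)(C)C(C)(C)O3)C(=O)O2
F5 | step 16 | pinacol allylboronate analogue of 21 (CH2Bpin in place of CH2Br) | OCC/C(C)=C\CC/C(C)=C/C[C@@H](OC(C)=O)[C@]1(C)O[C@H]1[C@@H]2C=C(CB3OC(C)(C)C(C)(C)O3)C(=O)O2
F6 | step 16 | pinacol allylboronate analogue of 22 (CH2Bpin in place of CH2Br) | O=CC/C(C)=C\CC/C(C)=C/C[C@@H](OC(C)=O)[C@]1(C)O[C@H]1[C@@H]2C=C(CB3OC(C)(C)C(C)(C)O3)C(=O)O2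
F7 | step 16 | 14-O-pinacolboryl ester of 24 | C=C1C(=O)O[C@H]2[C@H]1[C@@H](OB3OC(C)(C)C(C)(C)O3)C/C(C)=C\CC/C(C)=C/C[C@@H](OC(C)=O)[C@]1(C)O[C@@H]21
F8 | step 17 | 14-O-trifluoromethanesulfonate of 24 | C=C1C(=O)O[C@H]2[C@H]1[C@@H](OS(=O)(=O)C(F)(F)F)C/C(C)=C\CC/C(C)=C/C[C@@H](OC(C)=O)[C@]1(C)O[C@@H]21
F9 | step 17 | 14-O-nitrite of 26 | C=C1C(=O)O[C@H]2[C@H]1[C@H](ON=O)C/C(C)=C\CC/C(C)=C/C[C@@H](OC(C)=O)[C@]1(C)O[C@@H]21
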